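The 25-membered lactone ring is disconnected at C11–C12 (C1 = lactone carbonyl carbon, C24 = OCH2 carbon). Ring atoms C10–C13 are plain methylene groups, so they can be masked as a conjugated 1,3-diyne, whose central bond arises from oxidative homocoupling of two terminal alkynes. An Eglinton coupling with Cu(OAc)2 therefore forges C11–C12 and closes the macrocycle in one operation. Its substrate is an open-chain ester bearing an ethynyl group at each end, assembled from undec-10-ynoic acid (C1–C11) and tridec-12-yn-1-ol (C12–C24); the latter comes from 11-bromoundecan-1-ol and an acetylide without protecting groups. Exhaustive hydrogenation then converts the diyne into the saturated lactone.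

Key step: step 3

Remark: no compound on the main route has a stereocentre or a stereogenic double bond; acetylene is introduced as its commercial lithium acetylide ethylenediamine complex, which supplies C12 and C13.

Step 1
Reactants: 1 11-bromoundecan-1-ol; 2 lithium acetylide ethylenediamine complex (LiC≡CH·H2NCH2CH2NH2)
Product: 5 tridec-12-yn-1-ol, via lithium 11-bromoundecan-1-olate 3 (not isolated), via lithium tridec-12-yn-1-olate 4 (not isolated)
Conditions: 2 (3 equiv), DMSO, 10 °C to rt; then H2O
Reagents that add atoms: none
Why: One equivalent of acetylide deprotonates the hydroxyl group and the excess displaces the primary bromide of the weakly nucleophilic lithium alkoxide in an SN2 acetylide alkylation, a known protecting-group-free way from ω-bromoalkanols to ω-alkynols.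

Step 2
Reactants: 5 tridec-12-yn-1-ol; 6 undec-10-ynoic acid
Product: 7 tridec-12-yn-1-yl undec-10-ynoate
Conditions: DCC (1.1 equiv), DMAP (0.1 equiv), CH2Cl2, 0 °C to rt
Reagents that add atoms: none
Why: Steglich esterification of an unhindered acid with a primary alcohol should proceed cleanly, since DMAP relays the carbodiimide-activated acid to the alcohol and neither terminal alkyne reacts under these near-neutral conditions.

Step 3
Reactants: 7 tridec-12-yn-1-yl undec-10-ynoate
Product: 8 oxacyclopentacosa-11,13-diyn-2-one
Conditions: Cu(OAc)2·H2O (10 equiv), pyridine/Et2O 5:1 (v/v), 40 °C, syringe-pump addition of 7 over 12 h to ca. 1 mM final concentration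
Reagents that add atoms: none
Why: Acetate and pyridine assist deprotonation of each terminal alkyne at copper, and two copper acetylide units held in a bridged dicopper assembly collapse to the C(sp)–C(sp) bond between C11 and C12 while two divalent copper centres are reduced to monovalent copper. The closest known reaction type is the Eglinton variant of the Glaser coupling, a standard way of closing large rings from α,ω-diynes. The one ring formed is the 25-membered lactone ring, closed by end-to-end joining of the two alkyne termini of a single chain, a homocoupling macrocyclisation in which the new bond lies inside the ring and exo/endo descriptors do not apply. No stereocentre is created. The step needs ring closure to win over chain-to-chain coupling, which is secured on the substrate side by the strain-free fit of the linear C10–C13 diyne rod in a ring of this size, by the identity of the two termini (no cross-selectivity question) and by the inertness of the ester, and on the process side by slow addition that keeps the stationary concentration of the bis-alkyne very low.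

Step 4
Reactants: 8 oxacyclopentacosa-11,13-diyn-2-one
Product: 9 24-tetracosanolide (oxacyclopentacosan-2-one)
Conditions: H2 (1 atm), 10% Pd/C, EtOAc, rt
Reagents that add atoms: none
Why: Exhaustive heterogeneous hydrogenation should saturate the C10–C13 diyne with four equivalents of H2, while the lactone, the only other functional group, is inert to H2 over Pd/C and has no benzylic, allylic or propargylic C–O bond.

Compound list
1 | 11-bromoundecan-1-ol | OCCCCCCCCCCCBr | starting material
2 | lithium acetylide ethylenediamine complex, LiC≡CH·H2NCH2CH2NH2 | [Li]C#C.NCCN | starting material
3 | lithium 11-bromoundecan-1-olate | [Li+].[O-]CCCCCCCCCCCBr | intermediate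
4 | lithium tridec-12-yn-1-olate | [Li+].[O-]CCCCCCCCCCCC#C | intermediate
5 | tridec-12-yn-1-ol | OCCCCCCCCCCCC#C | intermediate
6 | undec-10-ynoic acid | C#CCCCCCCCCC(=O)O | starting material
7 | tridec-12-yn-1-yl undec-10-ynoate | C#CCCCCCCCCC(=O)OCCCCCCCCCCCC#C | intermediate
8 | oxacyclopentacosa-11,13-diyn-2-one | O=C1CCCCCCCCC#CC#CCCCCCCCCCCCO1 | intermediate
9 | 24-tetracosanolide (oxacyclopentacosan-2-one) | O=C1CCCCCCCCCCCCCCCCCCCCCCCO1 | target

Total step count: 4. Longest linear sequence: 4 steps (1 to 5 to 7 to 8 to 9).

Steps most likely to fail

Step 3 (macrocyclisation). Chain-to-chain coupling may outpace ring closure, so that linear and cyclic oligomers consume the bis-alkyne. The fallback moves the ring closure to the ester C–O bond and makes the C11–C12 bond between two separate molecules, where dilution plays no part. It sets out from 5. Bromination of the alkyne terminus (NBS, cat. AgNO3, acetone, rt) should give 13-bromotridec-12-yn-1-ol F1. Cadiot–Chodkiewicz coupling of this bromoalkyne with 6 (cat. CuCl, NH2OH·HCl, aqueous EtNH2, MeOH, 0 °C to rt) should give 24-hydroxytetracosa-10,12-diynoic acid F2. Hydrogenation (H2, 10% Pd/C, EtOAc/MeOH) should give 24-hydroxytetracosanoic acid F3. Yamaguchi macrolactonisation follows: 2,4,6-trichlorobenzoyl chloride and Et3N in THF should form 24-hydroxytetracosanoic 2,4,6-trichlorobenzoic anhydride F4 in the flask, and slow addition of it to DMAP in toluene at reflux should return to the route at the target 9.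

Step 1 (acetylide alkylation on the free alcohol). The bromide may be consumed by the alkoxide oxygen (ether formation), by the nitrogen of ethylenediamine, or by dehydrobromination before the acetylide carbon attacks. The fallback masks the hydroxyl group and sets out from 1. DHP with cat. PPTS in CH2Cl2 should give 2-[(11-bromoundecyl)oxy]oxane F5 (racemic at the acetal carbon). Alkylation with 2 (1.5 equiv) in DMSO should give 2-(tridec-12-yn-1-yloxy)oxane F6. Acetal cleavage with cat. TsOH·H2O in MeOH at rt should return to the route at 5.

Step 2 (esterification). The carbodiimide-activated acid may rearrange to an unreactive N-acylurea, and acyl transfer may then stall. The fallback reverses the polarity of the C–O bond formation, so that the acid is never activated. It sets out from 5. MsCl and Et3N in CH2Cl2 at 0 °C should give tridec-12-yn-1-yl methanesulfonate F7. SN2 displacement by the caesium carboxylate of 6 (Cs2CO3, DMF, 50 °C) should return to the route at 7.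

Further compounds
F1 | step 3 | 13-bromotridec-12-yn-1-ol | OCCCCCCCCCCCC#CBr
F2 | step 3 | 24-hydroxytetracosa-10,12-diynoic acid | OCCCCCCCCCCCC#CC#CCCCCCCCCC(=O)O
F3 | step 3 | 24-hydroxytetracosanoic acid | OCCCCCCCCCCCCCCCCCCCCCCCC(=O)O
F4 | step 3 | 24-hydroxytetracosanoic 2,4,6-trichlorobenzoic anhydride | OCCCCCCCCCCCCCCCCCCCCCCCC(=O)OC(=O)c1c(Cl)cc(Cl)cc1Cl
F5 | step 1 | 2-[(11-bromoundecyl)oxy]oxane (racemic) | BrCCCCCCCCCCCOC1CCCCO1
F6 | step 1 | 2-(tridec-12-yn-1-yloxy)oxane (racemic) | C#CCCCCCCCCCCCOC1CCCCO1
F7 | step 2 | tridec-12-yn-1-yl methanesulfonate | CS(=O)(=O)OCCCCCCCCCCCC#C
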